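**Plan**
- Cuts: the quinone is traced back to 3-hexadecylbenzene-1,2,4,5-tetrol. The C1–O and C5–O bonds are cut first (each back to a ring–CHO bond), then the two ring–formyl C–C bonds, and last the C3–chain bond.
- Enabling feature: on the single six-membered carbocycle, with hexadecyl on C3, oxygen sits on both ortho carbons (C2, C4) and both meta carbons (C1, C5), and only C6 bears hydrogen. A 2-hexadecylresorcinol dimethyl ether already holds C2–O and C4–O.
- C1 and C5 are the two carbons that lie ortho to one methoxy group and para to the other. They therefore accept formyl groups as electrophiles, and later migrate readily from the formyl carbon to a peroxide oxygen.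
- Forward order: no ring is built, because the benzene ring is bought. The sequence is chain attachment by lithiation/alkylation, twofold formylation, twofold Baeyer–Villiger oxygenation, removal of the formates and methyl ethers, and aerobic oxidation to the quinone.
- Stereochemistry: the target has no stereocentre and no configured double bond, so nothing has to be set.

Key step: step 3

Remark: the proton shift between the two hydroxyquinone tautomers of the target is degenerate (it returns the same constitution), so the tautomer drawn needs no separate control.

Step 1
Reactants: 1 1,3-dimethoxybenzene; 2 1-bromohexadecane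
Product: 4 2-hexadecyl-1,3-dimethoxybenzene, via 2,6-dimethoxyphenyllithium 3 (not isolated)
Conditions: 1 (1.2 equiv), n-BuLi (1.15 equiv), THF, 0 °C → rt; then 2 (1.0 equiv), rt → reflux
Reagents that add atoms: none
Why: Directed ortho-metalation removes only the C–H flanked by both methoxy groups (most acidic, doubly coordinated to lithium), and the aryllithium then displaces bromide from the primary halide by SN2 alkylation, a standard entry to 2-alkylresorcinol dimethyl ethers.

Step 2
Reactants: 4 2-hexadecyl-1,3-dimethoxybenzene; 5 dichloromethyl methyl ether
Product: 8 5-hexadecyl-4,6-dimethoxyisophthalaldehyde, via mono(α-chloro ether) 6 (not isolated), via bis(α-chloro ether) 7 (not isolated)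
Conditions: 5 (4 equiv), TiCl4 (5 equiv), CH2Cl2, 0 °C → rt; then ice/1 M HCl
Reagents that add atoms: dichloromethyl methyl ether 5, COC(Cl)Cl; water, O
Why: In this twofold Rieche formylation (Friedel–Crafts type) the two attacked carbons are each ortho to one methoxy and para to the other while the third free carbon is meta to both, the second site stays activated by both donors and is meta to the first acceptor so excess reagent should carry it through, and hydrolysis of the α-chloro ethers at work-up releases both aldehydes.

Step 3
Reactants: 8 5-hexadecyl-4,6-dimethoxyisophthalaldehyde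
Product: 10 5-hexadecyl-4,6-dimethoxy-1,3-phenylene diformate, via monoformate aldehyde 9 (not isolated)
Conditions: mCPBA (3 equiv), CH2Cl2, 0 °C → rt, dark
Reagents that add atoms: 3-chloroperoxybenzoic acid (mCPBA), O=C(OO)c1cccc(Cl)c1
Why: The peracid adds to a formyl carbon to give a tetrahedral peroxy (Criegee) adduct, the aryl carbon shifts from that carbon to the near peroxide oxygen antiperiplanar to the breaking O–O bond while 3-chlorobenzoate leaves, and this happens once at each aldehyde (through 9) to form the C1–O and C5–O bonds. The closest known reaction type is the Baeyer–Villiger (Dakin-type) oxidation of alkoxybenzaldehydes to aryl formates with a peracid, which is routine for 2,4-dialkoxy-3-alkylbenzaldehydes. No ring is closed and no stereocentre is created. The selectivity needed is aryl over hydride migration at both carbonyl groups, and it is secured because each migrating carbon has one methoxy group ortho and the other para, which stabilise the positive charge that builds up on the migrating ring, so the formate and not the benzoic acid should result. After the first migration the remaining aldehyde keeps both donors, and the new formyloxy group lies meta to the second migrating carbon, so little migratory aptitude is lost. The anhydrous, non-basic medium should keep the formates intact, which masks the phenols and shields the electron-rich ring from the excess peracid.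

Step 4
Reactants: 10 5-hexadecyl-4,6-dimethoxy-1,3-phenylene diformate
Product: 11 5-hexadecyl-4,6-dimethoxybenzene-1,3-diol
Conditions: HCl (cat.), MeOH/THF, rt, Ar
Reagents that add atoms: none
Why: Acid-catalysed transesterification cleaves aryl formates, which are among the most labile esters, without touching the aryl methyl ethers, and the acidic oxygen-free medium keeps the electron-rich diphenol from premature autoxidation.

Step 5
Reactants: 11 5-hexadecyl-4,6-dimethoxybenzene-1,3-diol
Product: 14 2,5-dihydroxy-3-hexadecyl-1,4-benzoquinone, via bis(bromodioxaborole) 12 (not isolated), via 3-hexadecylbenzene-1,2,4,5-tetrol 13 (not isolated)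
Conditions: BBr3 (5 equiv), CH2Cl2, −78 °C → rt; H2O, 0 °C; then air, EtOAc/pH 7 phosphate buffer, rt
Reagents that add atoms: none
Why: In this BBr3 aryl methyl ether cleavage boron binds each phenol and its neighbouring methoxy oxygen and bromide removes the methyl group, hydrolysis then frees tetrol 13, and its para-related oxygen pairs make it autoxidise in air to the 2,5-dihydroxy-1,4-benzoquinone, a doubly vinylogous acid at which oxidation should stop under neutral conditions.

**Compound list**
1 | 1,3-dimethoxybenzene | COc1cccc(OC)c1 | starting material
2 | 1-bromohexadecane | CCCCCCCCCCCCCCCCBr | starting material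
3 | 2,6-dimethoxyphenyllithium | [Li]c1c(OC)cccc1OC | intermediate (not isolated)
4 | 2-hexadecyl-1,3-dimethoxybenzene | CCCCCCCCCCCCCCCCc1c(OC)cccc1OC | intermediate
5 | dichloromethyl methyl ether | COC(Cl)Cl | starting material
6 | 1-[chloro(methoxy)methyl]-3-hexadecyl-2,4-dimethoxybenzene (titanium-bound; CHCl configuration undefined, erased on hydrolysis) | CCCCCCCCCCCCCCCCc1c(OC)ccc(C(Cl)OC)c1OC | intermediate (not isolated)
7 | 1,5-bis[chloro(methoxy)methyl]-3-hexadecyl-2,4-dimethoxybenzene (titanium-bound; CHCl configurations undefined, erased on hydrolysis) | CCCCCCCCCCCCCCCCc1c(OC)c(C(Cl)OC)cc(C(Cl)OC)c1OC | intermediate (not isolated)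
8 | 5-hexadecyl-4,6-dimethoxyisophthalaldehyde | CCCCCCCCCCCCCCCCc1c(OC)c(C=O)cc(C=O)c1OC | intermediate
9 | 5-formyl-3-hexadecyl-2,4-dimethoxyphenyl formate | CCCCCCCCCCCCCCCCc1c(OC)c(OC=O)cc(C=O)c1OC | intermediate (not isolated)
10 | 5-hexadecyl-4,6-dimethoxy-1,3-phenylene diformate | CCCCCCCCCCCCCCCCc1c(OC)c(OC=O)cc(OC=O)c1OC | intermediate
11 | 5-hexadecyl-4,6-dimethoxybenzene-1,3-diol | CCCCCCCCCCCCCCCCc1c(OC)c(O)cc(O)c1OC | intermediate
12 | 2,6-dibromo-4-hexadecylbenzo[1,2-d:4,5-d']bis[1,3,2]dioxaborole | CCCCCCCCCCCCCCCCc1c2OB(Br)Oc2cc2OB(Br)Oc12 | intermediate (not isolated)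
13 | 3-hexadecylbenzene-1,2,4,5-tetrol | CCCCCCCCCCCCCCCCc1c(O)c(O)cc(O)c1O | intermediate (not isolated)
14 | 2,5-dihydroxy-3-hexadecyl-1,4-benzoquinone | CCCCCCCCCCCCCCCCC1=C(O)C(=O)C=C(O)C1=O | target

**Total step count:** 5
**Longest linear sequence:** 5 steps (1 → 4 → 8 → 10 → 11 → 14)

**Steps most likely to fail**

Step 2.
- Risk: the formylation may stall after the first substitution, because the titanium-bound α-chloro ether behaves as an aryl oxocarbenium ion and drains the ring. Forcing the reaction invites Lewis-acid loss of a crowded methyl ether next to the new carbonyl group.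
- Fallback (halogen–metal exchange in place of electrophilic formylation): it sets out from 4.
- NBS (2.1 equiv, CH2Cl2/MeCN) should brominate the same two activated carbons to give 1,5-dibromo-3-hexadecyl-2,4-dimethoxybenzene F1.
- Twofold bromine–lithium exchange with t-BuLi (4.2 equiv, THF, −78 °C) should give (5-hexadecyl-4,6-dimethoxy-1,3-phenylene)dilithium F2.
- Quenching with DMF and acidic work-up comes back to the route at 8.

Step 3.
- Risk: at the second aldehyde, hydride migration to the carboxylic acid may compete, since both methoxy groups are twisted out of the ring plane by their two neighbours and donate less. Early loss of a formate would also expose a phenol to over-oxidation by the peracid.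
- Fallback (boron-to-oxygen in place of carbon-to-oxygen migration): it sets out from 4.
- It passes through 1,5-dibromo-3-hexadecyl-2,4-dimethoxybenzene F1 and (5-hexadecyl-4,6-dimethoxy-1,3-phenylene)dilithium F2, made as described for step 2.
- Trapping with 2-isopropoxy-4,4,5,5-tetramethyl-1,3,2-dioxaborolane should give 2,2'-(5-hexadecyl-4,6-dimethoxy-1,3-phenylene)bis(4,4,5,5-tetramethyl-1,3,2-dioxaborolane) F3.
- Oxidation with NaBO3·4H2O in THF/H2O comes back to the route at 11, bypassing 8 and 10.

Step 5.
- Risk: cleavage of the flanked methyl ethers may be incomplete. The very electron-rich tetrol may also suffer uncontrolled oxidation, with peroxide-driven ring degradation during aeration.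
- Fallback (oxidise first, deprotect afterwards): it sets out from 11.
- Oxidative demethylation of one para hydroxy/methoxy pair with (NH4)2Ce(NO3)6 in MeCN/H2O at 0 °C should give 3-hexadecyl-5-hydroxy-2-methoxy-1,4-benzoquinone F4.
- The remaining methoxy group of F4 is a vinylogous methyl ester. Hydrolysis with aqueous NaOH/EtOH followed by acidification comes back to the route at 14, and the tetrol is never formed.

**Further compounds**
F1 | step 2 | 1,5-dibromo-3-hexadecyl-2,4-dimethoxybenzene | CCCCCCCCCCCCCCCCc1c(OC)c(Br)cc(Br)c1OC
F2 | step 2 | (5-hexadecyl-4,6-dimethoxy-1,3-phenylene)dilithium | CCCCCCCCCCCCCCCCc1c(OC)c([Li])cc([Li])c1OC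
F3 | step 3 | 2,2'-(5-hexadecyl-4,6-dimethoxy-1,3-phenylene)bis(4,4,5,5-tetramethyl-1,3,2-dioxaborolane) | CCCCCCCCCCCCCCCCc1c(OC)c(B2OC(C)(C)C(C)(C)O2)cc(B3OC(C)(C)C(C)(C)O3)c1OC
F4 | step 5 | 3-hexadecyl-5-hydroxy-2-methoxy-1,4-benzoquinone | CCCCCCCCCCCCCCCCC1=C(OC)C(=O)C=C(O)C1=O
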